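Ring C of the isoflavan-4-ol is cut at O1–C8a, C4–C4a and O1–C2. The feature exploited is the ortho pair on ring A: C8a bears the ring oxygen O1 and its neighbour C4a bears C4, exactly what the two carbons of an aryne can acquire at once from the C=O group of a 2-arylacrolein. Carbonyl [2+2] addition, benzoxete opening and oxa-6π closure then deliver the whole 3-aryl-2H-chromene in one operation. The aryne precursor is an o-silylaryl triflate whose removable C5 bromine fixes the regiochemistry; bromine is introduced last, by directed metalation. The partner is the benzyl-protected ring B acrolein. Debromination, reagent-controlled hydroboration (C3/C4 trans) and neutral hydrogenolysis finish the route.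

Key step: step 11

Remark on the chemistry: the target is read as the (3S,4R) isomer, in which the aryl group on C3 and the hydroxyl on C4 lie on opposite faces of ring C (trans).

Step 1
Reactants: 1 4-(benzyloxy)-3-methoxybenzaldehyde (O-benzylvanillin)
Product: 3 4-(benzyloxy)-3-methoxyphenol, via aryl formate 2 (not isolated)
Conditions: mCPBA, CH2Cl2, 0 °C to rt; then K2CO3, MeOH, rt
Reagents that add atoms: 3-chloroperoxybenzoic acid (mCPBA), OOC(=O)c1cccc(Cl)c1
Why: Dakin (Baeyer–Villiger-type) oxidation, in which the electron-rich aryl group migrates to oxygen in the peracid adduct and the resulting formate 2 is methanolysed to the phenol.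

Step 2
Reactants: 3 4-(benzyloxy)-3-methoxyphenol
Product: 4 4-(benzyloxy)-2-bromo-5-methoxyphenol
Conditions: NBS, MeCN, −10 to 0 °C
Reagents that add atoms: N-bromosuccinimide, O=C1CCC(=O)N1Br
Why: Electrophilic aromatic bromination should occur at the position ortho to the hydroxyl and para to the methoxy group, the most activated and least crowded site of a 3,4-dialkoxyphenol.

Step 3
Reactants: 4 4-(benzyloxy)-2-bromo-5-methoxyphenol
Product: 7 4-(benzyloxy)-5-methoxy-2-(trimethylsilyl)phenol, via silyl ether 5 (not isolated), via aryllithium 6 (not isolated)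
Conditions: HMDS, THF, 65 °C, then evaporation; n-BuLi, THF, −78 °C to rt; aq. NH4Cl
Reagents that add atoms: hexamethyldisilazane, C[Si](C)(C)N[Si](C)(C)C
Why: O-silylation followed by bromine–lithium exchange triggers a 1,3 oxygen-to-carbon silyl shift (retro-Brook rearrangement), the standard entry to o-silylphenols, and places silicon on the future C8a while no other halogen is on the ring.

Step 4
Reactants: 7 4-(benzyloxy)-5-methoxy-2-(trimethylsilyl)phenol
Product: 8 4-(benzyloxy)-5-methoxy-2-(trimethylsilyl)phenyl N-isopropylcarbamate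
Conditions: iPrNCO, Et3N (cat.), CH2Cl2, rt to 40 °C
Reagents that add atoms: isopropyl isocyanate, CC(C)N=C=O
Why: Base-catalysed addition of the phenol to the isocyanate (carbamoylation) installs a group that directs metalation and can later be removed by elimination.

Step 5
Reactants: 8 4-(benzyloxy)-5-methoxy-2-(trimethylsilyl)phenyl N-isopropylcarbamate
Product: 12 4-(benzyloxy)-2-bromo-3-methoxy-6-(trimethylsilyl)phenyl N-isopropylcarbamate, via N-silyl carbamate 9 (not isolated), via aryllithium 10 (not isolated), via N-silyl bromide 11 (not isolated)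
Conditions: TBSOTf, TMEDA, Et2O, 0 °C to rt; n-BuLi, TMEDA, −78 °C; BrCl2CCCl2Br, −78 °C to rt; aq. NaHSO4
Reagents that add atoms: 1,2-dibromo-1,1,2,2-tetrachloroethane, ClC(Cl)(Br)C(Cl)(Cl)Br
Why: Directed ortho-metalation after transient N-silylation should lithiate the only free position ortho to the carbamate, which is also ortho to the methoxy group, and the aryllithium is quenched by a positive-bromine donor, so that bromine enters last and never meets an alkyllithium.

Step 6
Reactants: 12 4-(benzyloxy)-2-bromo-3-methoxy-6-(trimethylsilyl)phenyl N-isopropylcarbamate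
Product: 14 4-(benzyloxy)-2-bromo-3-methoxy-6-(trimethylsilyl)phenyl trifluoromethanesulfonate, via phenol 13 (not isolated)
Conditions: DBU, Et2NH, MeCN, 40 °C; then PhNTf2, rt
Reagents that add atoms: N-phenylbis(trifluoromethanesulfonimide), O=S(=O)(N(c1ccccc1)S(=O)(=O)C(F)(F)F)C(F)(F)F
Why: DBU removes the carbamate N–H proton and the anion expels the phenoxide (E1cB elimination, the isocyanate being trapped by Et2NH as a urea), which is triflated in the same pot, a sequence established for o-silylaryl carbamates.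

Step 7
Reactants: 15 2,3-dimethoxyphenol
Product: 16 2,3-dimethoxy-1,4-benzoquinone
Conditions: (KSO3)2NO, KH2PO4, H2O/acetone, rt
Reagents that add atoms: potassium nitrosodisulfonate (KSO3)2NO, [K+].[K+].[O]N(S(=O)(=O)[O-])S(=O)(=O)[O-]
Why: Teuber oxidation, in which the nitrosodisulfonate radical converts a phenol with a free para position into the p-quinone without touching the methoxy groups.

Step 8
Reactants: 16 2,3-dimethoxy-1,4-benzoquinone
Product: 18 1,4-bis(benzyloxy)-2,3-dimethoxybenzene, via hydroquinone 17 (not isolated)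
Conditions: Na2S2O4, H2O/EtOAc, rt; then BnBr, K2CO3, DMF, 50 °C, under argon
Reagents that add atoms: benzyl bromide, BrCc1ccccc1
Why: Dithionite reduction to the hydroquinone and Williamson benzylation of both phenoxides should give a symmetrical arene whose two free ring positions are equivalent.

Step 9
Reactants: 18 1,4-bis(benzyloxy)-2,3-dimethoxybenzene
Product: 19 1,4-bis(benzyloxy)-5-bromo-2,3-dimethoxybenzene
Conditions: NBS, MeCN, 0 °C to rt, dark
Reagents that add atoms: N-bromosuccinimide, O=C1CCC(=O)N1Br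
Why: Electrophilic aromatic bromination of the tetraalkoxybenzene should stop after one substitution because the two open positions are equivalent and the first bromine deactivates the ring.

Step 10
Reactants: 19 1,4-bis(benzyloxy)-5-bromo-2,3-dimethoxybenzene; 20 2-bromo-3,3-diethoxyprop-1-ene (2-bromoacrolein diethyl acetal)
Product: 24 2-[2,5-bis(benzyloxy)-3,4-dimethoxyphenyl]prop-2-enal, via aryllithium 21 (not isolated), via arylzinc chloride 22 (not isolated), via diethyl acetal 23 (not isolated)
Conditions: n-BuLi, THF, −78 °C; ZnCl2, −78 °C to rt; 20, Pd(PPh3)4 (3 mol%), 50 °C; then 1 M HCl, 0 °C to rt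
Reagents that add atoms: water, O
Why: Bromine–lithium exchange and transmetalation give an arylzinc that should undergo Negishi cross-coupling with the vinyl bromide 20, and dilute acid then hydrolyses the acetal to the α-aryl enal, which is used promptly because 2-arylacroleins dimerise on storage.

Step 11
Reactants: 14 4-(benzyloxy)-2-bromo-3-methoxy-6-(trimethylsilyl)phenyl trifluoromethanesulfonate; 24 2-[2,5-bis(benzyloxy)-3,4-dimethoxyphenyl]prop-2-enal
Product: 28 7-(benzyloxy)-3-[2,5-bis(benzyloxy)-3,4-dimethoxyphenyl]-5-bromo-6-methoxy-2H-chromene, via aryne 25 (not isolated), via benzoxete 26 (not isolated), via o-quinone methide 27 (not isolated)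
Conditions: CsF, MeCN, rt to 40 °C, 14 (1.3 equiv) added slowly to 24
Reagents that add atoms: none
Why: Fluoride removes the silyl group of 14 and triflate departs to give aryne 25, whose strained bond is polarised by the C5 bromine so that the carbonyl oxygen of 24 adds to the distal carbon (future C8a) while the negative charge develops at C4a beside bromine and closes on the carbonyl carbon, a stepwise polar [2+2] that forms O1–C8a and C4–C4a in benzoxete 26. Thermal four-electron ring opening of 26 gives o-quinone methide 27, in which the peri bromine disfavours the geometry with the vinyl arm next to C5 and so holds it next to the carbonyl oxygen. A thermal disrotatory oxa-6π electrocyclisation of this 1-oxatriene then forms O1–C2, closing the six-membered pyran ring (ring C) and restoring the aromaticity of ring A. The closest known reaction type is the fluoride-triggered annulation of arynes with α,β-unsaturated aldehydes to 2H-chromenes through benzoxetes and o-quinone methides. No stereocenter is created, since C2 arrives as CH2 and C3=C4 as an alkene. The selectivity required is regiochemical (oxygen on C8a, carbon on C4a), which the 3-haloaryne polarisation secures because the two ring A oxygens sit one meta and one para to each aryne carbon and cancel; slow release of the aryne into the enal limits ene and [4+2] side reactions.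

Step 12
Reactants: 28 7-(benzyloxy)-3-[2,5-bis(benzyloxy)-3,4-dimethoxyphenyl]-5-bromo-6-methoxy-2H-chromene
Product: 30 7-(benzyloxy)-3-[2,5-bis(benzyloxy)-3,4-dimethoxyphenyl]-6-methoxy-2H-chromene, via aryllithium 29 (not isolated)
Conditions: n-BuLi, THF, −78 °C; then MeOH, −78 °C to rt
Reagents that add atoms: none
Why: Bromine–lithium exchange at −78 °C is faster than any deprotonation and the aryllithium is protonated by methanol (hydrodebromination), which removes the directing halogen before the bulky borane must reach C4 and before hydrogenolysis could release HBr.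

Step 13
Reactants: 30 7-(benzyloxy)-3-[2,5-bis(benzyloxy)-3,4-dimethoxyphenyl]-6-methoxy-2H-chromene
Product: 32 (3S,4R)-7-(benzyloxy)-3-[2,5-bis(benzyloxy)-3,4-dimethoxyphenyl]-6-methoxychroman-4-ol, via dialkylborane 31 (not isolated)
Conditions: IpcBH2 [from (+)-α-pinene], THF, −25 to 0 °C; then NaOH, H2O2, 0 °C to rt
Reagents that add atoms: hydrogen peroxide, OO
Why: Asymmetric hydroboration–oxidation with monoisopinocampheylborane places boron on the less substituted C4 and hydrogen on C3 from the same face, so that after oxidation with retention the C3 aryl group and the C4 hydroxyl are trans, and the face is chosen by the reagent, the borane from (+)-α-pinene being expected by analogy with 1-arylcycloalkenes to give the (3S,4R) isomer (the antipodal borane is the alternative should the sense prove opposite).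

Step 14
Reactants: 32 (3S,4R)-7-(benzyloxy)-3-[2,5-bis(benzyloxy)-3,4-dimethoxyphenyl]-6-methoxychroman-4-ol
Product: 33 (3S,4R)-3-(2,5-dihydroxy-3,4-dimethoxyphenyl)-6-methoxy-3,4-dihydro-2H-chromene-4,7-diol
Conditions: H2 (1 atm), Pd/C, NaHCO3 (solid), EtOAc, rt
Reagents that add atoms: none
Why: Catalytic hydrogenolysis of the three aryl benzyl ethers in a buffered aprotic medium should be faster than cleavage of the benzylic C4–O bond, avoids the acid or base that would ionise the 4-hydroxyl or oxidise the hydroquinone ring, and touches neither stereocenter.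

Compound list

1 | 4-(benzyloxy)-3-methoxybenzaldehyde (O-benzylvanillin) | COc1cc(C=O)ccc1OCc1ccccc1 | starting material
2 | 4-(benzyloxy)-3-methoxyphenyl formate | COc1cc(OC=O)ccc1OCc1ccccc1 | intermediate
3 | 4-(benzyloxy)-3-methoxyphenol | COc1cc(O)ccc1OCc1ccccc1 | intermediate
4 | 4-(benzyloxy)-2-bromo-5-methoxyphenol | COc1cc(O)c(Br)cc1OCc1ccccc1 | intermediate
5 | [4-(benzyloxy)-2-bromo-5-methoxyphenoxy]trimethylsilane | COc1cc(O[Si](C)(C)C)c(Br)cc1OCc1ccccc1 | intermediate
6 | {5-(benzyloxy)-4-methoxy-2-[(trimethylsilyl)oxy]phenyl}lithium | COc1cc(O[Si](C)(C)C)c([Li])cc1OCc1ccccc1 | intermediate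
7 | 4-(benzyloxy)-5-methoxy-2-(trimethylsilyl)phenol | COc1cc(O)c([Si](C)(C)C)cc1OCc1ccccc1 | intermediate
8 | 4-(benzyloxy)-5-methoxy-2-(trimethylsilyl)phenyl N-isopropylcarbamate | COc1cc(OC(=O)NC(C)C)c([Si](C)(C)C)cc1OCc1ccccc1 | intermediate
9 | 4-(benzyloxy)-5-methoxy-2-(trimethylsilyl)phenyl N-(tert-butyldimethylsilyl)-N-isopropylcarbamate | COc1cc(OC(=O)N(C(C)C)[Si](C)(C)C(C)(C)C)c([Si](C)(C)C)cc1OCc1ccccc1 | intermediate
10 | 2-lithio derivative of 9 (lithium on the ring carbon between the carbamate oxygen and the methoxy group) | COc1c([Li])c(OC(=O)N(C(C)C)[Si](C)(C)C(C)(C)C)c([Si](C)(C)C)cc1OCc1ccccc1 | intermediate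
11 | 4-(benzyloxy)-2-bromo-3-methoxy-6-(trimethylsilyl)phenyl N-(tert-butyldimethylsilyl)-N-isopropylcarbamate | COc1c(Br)c(OC(=O)N(C(C)C)[Si](C)(C)C(C)(C)C)c([Si](C)(C)C)cc1OCc1ccccc1 | intermediate
12 | 4-(benzyloxy)-2-bromo-3-methoxy-6-(trimethylsilyl)phenyl N-isopropylcarbamate | COc1c(Br)c(OC(=O)NC(C)C)c([Si](C)(C)C)cc1OCc1ccccc1 | intermediate
13 | 4-(benzyloxy)-2-bromo-3-methoxy-6-(trimethylsilyl)phenol | COc1c(Br)c(O)c([Si](C)(C)C)cc1OCc1ccccc1 | intermediate
14 | 4-(benzyloxy)-2-bromo-3-methoxy-6-(trimethylsilyl)phenyl trifluoromethanesulfonate | COc1c(Br)c(OS(=O)(=O)C(F)(F)F)c([Si](C)(C)C)cc1OCc1ccccc1 | intermediate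
15 | 2,3-dimethoxyphenol | COc1cccc(O)c1OC | starting material
16 | 2,3-dimethoxy-1,4-benzoquinone | COC1=C(OC)C(=O)C=CC1=O | intermediate
17 | 2,3-dimethoxybenzene-1,4-diol | COc1c(O)ccc(O)c1OC | intermediate
18 | 1,4-bis(benzyloxy)-2,3-dimethoxybenzene | COc1c(OCc2ccccc2)ccc(OCc2ccccc2)c1OC | intermediate
19 | 1,4-bis(benzyloxy)-5-bromo-2,3-dimethoxybenzene | COc1c(OCc2ccccc2)cc(Br)c(OCc2ccccc2)c1OC | intermediate
20 | 2-bromo-3,3-diethoxyprop-1-ene (2-bromoacrolein diethyl acetal) | C=C(Br)C(OCC)OCC | starting material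
21 | [2,5-bis(benzyloxy)-3,4-dimethoxyphenyl]lithium | [Li]c1cc(OCc2ccccc2)c(OC)c(OC)c1OCc1ccccc1 | intermediate
22 | [2,5-bis(benzyloxy)-3,4-dimethoxyphenyl]zinc chloride | Cl[Zn]c1cc(OCc2ccccc2)c(OC)c(OC)c1OCc1ccccc1 | intermediate
23 | 1,4-bis(benzyloxy)-5-(3,3-diethoxyprop-1-en-2-yl)-2,3-dimethoxybenzene | C=C(C(OCC)OCC)c1cc(OCc2ccccc2)c(OC)c(OC)c1OCc1ccccc1 | intermediate
24 | 2-[2,5-bis(benzyloxy)-3,4-dimethoxyphenyl]prop-2-enal | C=C(C=O)c1cc(OCc2ccccc2)c(OC)c(OC)c1OCc1ccccc1 | intermediate
25 | 5-(benzyloxy)-3-bromo-4-methoxybenzyne (1,2-didehydrobenzene) | COC1=C(Br)C#CC=C1OCc1ccccc1 | intermediate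
26 | 5-(benzyloxy)-2-{1-[2,5-bis(benzyloxy)-3,4-dimethoxyphenyl]ethenyl}-3-bromo-4-methoxy-2H-benzoxete (racemic at C2) | COc1c(OCc2ccccc2)cc2OC(C(=C)c3cc(OCc4ccccc4)c(OC)c(OC)c3OCc3ccccc3)c2c1Br | intermediate
27 | 3-(benzyloxy)-6-{2-[2,5-bis(benzyloxy)-3,4-dimethoxyphenyl]prop-2-en-1-ylidene}-5-bromo-4-methoxycyclohexa-2,4-dien-1-one (vinyl arm on the side of the carbonyl oxygen) | COC1=C(Br)/C(=C/C(=C)c2cc(OCc3ccccc3)c(OC)c(OC)c2OCc2ccccc2)C(=O)C=C1OCc1ccccc1 | intermediate
28 | 7-(benzyloxy)-3-[2,5-bis(benzyloxy)-3,4-dimethoxyphenyl]-5-bromo-6-methoxy-2H-chromene | COc1c(OCc2ccccc2)cc2OCC(c3cc(OCc4ccccc4)c(OC)c(OC)c3OCc3ccccc3)=Cc2c1Br | intermediate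
29 | {7-(benzyloxy)-3-[2,5-bis(benzyloxy)-3,4-dimethoxyphenyl]-6-methoxy-2H-chromen-5-yl}lithium | COc1c(OCc2ccccc2)cc2OCC(c3cc(OCc4ccccc4)c(OC)c(OC)c3OCc3ccccc3)=Cc2c1[Li] | intermediate
30 | 7-(benzyloxy)-3-[2,5-bis(benzyloxy)-3,4-dimethoxyphenyl]-6-methoxy-2H-chromene | COc1c(OCc2ccccc2)cc2OCC(c3cc(OCc4ccccc4)c(OC)c(OC)c3OCc3ccccc3)=Cc2c1 | intermediate
31 | (isopinocampheyl){7-(benzyloxy)-3-[2,5-bis(benzyloxy)-3,4-dimethoxyphenyl]-6-methoxychroman-4-yl}borane (boron on C4 trans to the C3 aryl group, ring configuration as in 32, isopinocampheyl group from (+)-α-pinene) | COc1cc2c(cc1OCc1ccccc1)OC[C@H](c1cc(OCc3ccccc3)c(OC)c(OC)c1OCc1ccccc1)[C@H]2B[C@@H]1C[C@@H]2C[C@@H](C2(C)C)[C@H]1C | intermediate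
32 | (3S,4R)-7-(benzyloxy)-3-[2,5-bis(benzyloxy)-3,4-dimethoxyphenyl]-6-methoxychroman-4-ol | COc1cc2c(cc1OCc1ccccc1)OC[C@H](c1cc(OCc3ccccc3)c(OC)c(OC)c1OCc1ccccc1)[C@H]2O | intermediate
33 | (3S,4R)-3-(2,5-dihydroxy-3,4-dimethoxyphenyl)-6-methoxy-3,4-dihydro-2H-chromene-4,7-diol | COc1cc2c(cc1O)OC[C@H](c1cc(O)c(OC)c(OC)c1O)[C@H]2O | target

Total step count: 14. Longest linear sequence: 10 (steps 1–6, then 11–14); the ring B branch (steps 7–10) joins at step 11.

Steps most likely to fail

First, step 11. The aryne may be consumed by ene or [4+2] reactions with the enal, the enal may oligomerise under fluoride, or oxygen may add to the wrong aryne carbon. The fallback leaves the aryne aside and reaches the chromene by boron-templated ortho-condensation of a phenol with the same enal; it sets out from 24 and returns to the route at 30, so that step 12 is no longer needed. Purchased 3-(benzyloxy)-4-methoxybenzaldehyde would be oxidised (mCPBA, CH2Cl2; then K2CO3, MeOH) through 3-(benzyloxy)-4-methoxyphenyl formate F1 to 3-(benzyloxy)-4-methoxyphenol F2. F2 and 24 would then be heated with PhB(OH)2 and catalytic propionic acid in toluene with removal of water. This should form, at the ring position para to the benzyloxy group, 7-(benzyloxy)-4-{1-[2,5-bis(benzyloxy)-3,4-dimethoxyphenyl]ethenyl}-6-methoxy-2-phenyl-4H-1,3,2-benzodioxaborinine F3. Continued heating should expel the boronic acid and close ring C by the same oxa-6π step to give 30.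

Second, step 13. The chiral borane may discriminate poorly between the two alkene faces, or add too slowly to the hindered trisubstituted alkene. The fallback replaces asymmetric induction by resolution; it sets out from 30 and returns at 32. Hydroboration with BH3·SMe2 (THF, 0 °C; then NaOH, H2O2) should give the trans alcohol as a racemate, that is 32 together with its mirror image (3R,4S)-7-(benzyloxy)-3-[2,5-bis(benzyloxy)-3,4-dimethoxyphenyl]-6-methoxychroman-4-ol F4. Kinetic resolution by lipase-catalysed acetylation (immobilised Candida antarctica lipase B, vinyl acetate, MTBE, 40 °C) should convert the (4R) alcohol, the enantiomer usually preferred for cyclic benzylic carbinols of this shape, into (3S,4R)-7-(benzyloxy)-3-[2,5-bis(benzyloxy)-3,4-dimethoxyphenyl]-6-methoxychroman-4-yl acetate F5 and leave F4. After chromatographic separation, methanolysis of F5 (K2CO3, MeOH) would return 32.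

Third, step 14. Once the C7 phenol para to C4 is unmasked, the benzylic C4–O bond may be hydrogenolysed, or the carbinol may ionise on the catalyst surface. The fallback masks the carbinol during debenzylation; it sets out from 32 and returns at 33. Silylation (TBSOTf, 2,6-lutidine, CH2Cl2, −78 °C) should give (3S,4R)-7-(benzyloxy)-3-[2,5-bis(benzyloxy)-3,4-dimethoxyphenyl]-4-[(tert-butyldimethylsilyl)oxy]-6-methoxychromane F6. Hydrogenolysis (H2, Pd/C, EtOAc) should then give (3S,4R)-4-[(tert-butyldimethylsilyl)oxy]-3-(2,5-dihydroxy-3,4-dimethoxyphenyl)-6-methoxychroman-7-ol F7. Buffered desilylation (TBAF, AcOH, THF, 0 °C, under argon) would release 33.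

Further compounds

F1 | step 11 | 3-(benzyloxy)-4-methoxyphenyl formate | COc1ccc(OC=O)cc1OCc1ccccc1
F2 | step 11 | 3-(benzyloxy)-4-methoxyphenol | COc1ccc(O)cc1OCc1ccccc1
F3 | step 11 | 7-(benzyloxy)-4-{1-[2,5-bis(benzyloxy)-3,4-dimethoxyphenyl]ethenyl}-6-methoxy-2-phenyl-4H-1,3,2-benzodioxaborinine (racemic at C4) | COc1cc2C(C(=C)c3cc(OCc4ccccc4)c(OC)c(OC)c3OCc3ccccc3)OB(c3ccccc3)Oc2cc1OCc1ccccc1
F4 | step 13 | (3R,4S)-7-(benzyloxy)-3-[2,5-bis(benzyloxy)-3,4-dimethoxyphenyl]-6-methoxychroman-4-ol | COc1cc2c(cc1OCc1ccccc1)OC[C@@H](c1cc(OCc3ccccc3)c(OC)c(OC)c1OCc1ccccc1)[C@@H]2O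
F5 | step 13 | (3S,4R)-7-(benzyloxy)-3-[2,5-bis(benzyloxy)-3,4-dimethoxyphenyl]-6-methoxychroman-4-yl acetate | COc1cc2c(cc1OCc1ccccc1)OC[C@H](c1cc(OCc3ccccc3)c(OC)c(OC)c1OCc1ccccc1)[C@H]2OC(C)=O
F6 | step 14 | (3S,4R)-7-(benzyloxy)-3-[2,5-bis(benzyloxy)-3,4-dimethoxyphenyl]-4-[(tert-butyldimethylsilyl)oxy]-6-methoxychromane | COc1cc2c(cc1OCc1ccccc1)OC[C@H](c1cc(OCc3ccccc3)c(OC)c(OC)c1OCc1ccccc1)[C@H]2O[Si](C)(C)C(C)(C)C
F7 | step 14 | (3S,4R)-4-[(tert-butyldimethylsilyl)oxy]-3-(2,5-dihydroxy-3,4-dimethoxyphenyl)-6-methoxychroman-7-ol | COc1cc2c(cc1O)OC[C@H](c1cc(O)c(OC)c(OC)c1O)[C@H]2O[Si](C)(C)C(C)(C)C
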